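**Two columns.** Alder carries 4.00 times the added ligand of birch, yet after 40.0 h it holds 67% of its starting material against 64% in birch. The flask has an added ligand charge between those two, so it can be read from both.

| setting | birch | alder | ash | flask |
|---|---|---|---|---|
| starting material | 0.050 M | 0.050 M | 0.025 M | 0.050 M |
| coupling partner | 0.055 M | 0.055 M | 0.055 M | 0.0550 M |
| free catalyst | 50 µM | 50 µM | 50 µM | 50 µM |
| added ligand | 0.13 mM | 0.52 mM | 0.26 mM | 0.26 mM |
| remark | run made earlier | run made earlier | run made earlier |  |

| run | time / h | product / % | starting material / % |
|---|---|---|---|
| birch | 3.00 | 2 | 95 |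
| birch | 5.00 | 7 | 94 |
| birch | 8.00 | 9 | 93 |
| birch | 15.0 | 14 | 81 |
| birch | 25.0 | 22 | 76 |
| birch | 40.0 | 35 | 64 |
| alder | 3.00 | 2 | 96 |
| alder | 5.00 | 8 | 96 |
| alder | 8.00 | 4 | 90 |
| alder | 15.0 | 14 | 87 |
| alder | 25.0 | 22 | 79 |
| alder | 40.0 | 33 | 67 |
| ash | 8.00 | 10 | 85 |
| ash | 15.0 | 24 | 80 |
| ash | 25.0 | 37 | 67 |
| ash | 30.0 | 39 | 60 |
| ash | 40.0 | 49 | 52 |

(scatter of a reading: 1.5 percentage points)

- percent here means starting material units held: one spent catalyst counts as two
- reactions considered so far: coupling partner + catalyst intermediate A -> catalyst intermediate B; free catalyst + added ligand <-> idle complex; 2 catalyst intermediate B -> spent catalyst; catalyst intermediate B -> free catalyst + product; starting material + free catalyst <-> catalyst intermediate A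
- no earlier run changes the charge of free catalyst; that part of a forecast is a guess
- no earlier run changes the charge of coupling partner; that part of a forecast is a guess

1. factor on the rate of making product when 20% of the starting material are converted if coupling partner is charged twice over
2. factor on the rate when 20% of the starting material are converted if free catalyst is charged at 500 µM instead

**The clock.** Take the fraction left, not the fraction made. The clock constant, the logarithm of charge over what is left, divided by time, comes from the starting material of birch and alder at that last reading, averaged, as 0.0106 h⁻¹. The product column, with charge minus product counted as left, gives 0.0104 h⁻¹. These are separate readings, each good to 1.5 percentage points, and they agree, so the constant is trusted.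

**Its reach.** Ash, at half the starting material, reads 0.0163 h⁻¹, larger, so the constant belongs to this charge of starting material. With rate equal to the constant times c(starting material), the flask should reach 20% conversion after 21.1 h, at 0.423 mM h⁻¹. Scaled with free catalyst, the constant becomes 0.106 h⁻¹ at 500 µM, a factor of 10.0. That factor is a guess, since no earlier run changes the catalyst charge, and no earlier run changes coupling partner either.

**The forecast.** It sets 1.4 for doubled coupling partner and 8.8 for the catalyst, below the factor reckoned here, since loss of catalyst intermediate B “could trim this”.

    coupling partner + catalyst intermediate A → catalyst intermediate B (k = 710 M⁻¹ h⁻¹)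
    free catalyst + added ligand ⇌ idle complex (K = 2400 M⁻¹, k = 160 M⁻¹ h⁻¹)
    2 catalyst intermediate B → spent catalyst (k = 280 M⁻¹ h⁻¹)
    catalyst intermediate B → free catalyst + product (k = 26.0 h⁻¹)
    starting material + free catalyst ⇌ catalyst intermediate A (K = 1200 M⁻¹, k = 870 M⁻¹ h⁻¹)

**The result.** The answers are 1.18 and 11.2. The flask reaches 20% at 0.874 d, close to the reckoned 21.1 h, and after 2.00 d it holds 61% of its starting material against 60.2% from the clock. Multiplied by that factor, the clock constant comes to 0.119 h⁻¹ at 500 µM, above the scaled 0.106 h⁻¹. Part of the reason lies in idle complex, a form outside the working round: at 20% conversion the flask's apparent order in free catalyst is 1.1, and without the undoing of idle complex into free catalyst and added ligand it is 1.3.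

The runs stem from a simulated flask from invented constants.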